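**Remark on the chemistry.** Locants follow the hydrindanone core of the target: C1 carries the acetoxyethyl group (its carbinol carbon is called C8), C2 is the ketone carbon, C3a and C7a are the ring-fusion carbons, C4 carries the methylene group, C5 and C6 the ester oxygens, C7 the oxirane. β is the face of H-3a, H-7, O-5 and O-6; α is the face of H-7a. (S)-Citramalic acid, (S)-but-3-yn-2-ol and (R)-2-methylbutanoic acid are taken as purchasable single enantiomers.

## Retrosynthetic overview

1. The oxirane is closed last from a 1,2-diol on C7; the C5 and C6 esters and the C8 acetate are put on just before, on a trans-hydrindanone that already holds every ring stereocenter.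
2. Ring B (C1–C2–C3–C3a–C7a) is made from a four-membered ring. A cyclobutyl silyl ether at C2 (ring C2–C3–C3a–C7a) carrying the trans-epoxide C1–C8 is enlarged by a Lewis-acid 1,2-shift of C7a from C2 to C1, which forms the C1–C7a bond. The enabling feature is that C1 lies between the C2 carbonyl and the carbinol carbon C8: O=C2–C1–C8–O is the aldol-type pattern that an epoxy-carbinol semipinacol shift delivers, with ring carbon C7a as the migrating group.
3. The cyclobutane comes from an enone–alkene [2+2] photocycloaddition of a ring A cyclohexenone (C4=O, C3a=C7a) with a 2-silyloxyvinyl epoxide; the C4 ketone then becomes the exocyclic methylene.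
4. Ring A comes from an organocatalytic Michael/aldol annulation of a citramalic-acid-derived aldehyde with methyl vinyl ketone, then cis-dihydroxylation (O-5, O-6) and dehydrogenation.
5. Order of ring formation: dioxolane (masked oxirane) → ring A → cyclobutane → ring B (key step) → oxirane.

Key step: step 13

## Route

Step 1
Reactants: 1 (S)-citramalic acid
Product: 2 (2S)-2-methylbutane-1,2,4-triol
Conditions: BH3·SMe2, B(OMe)3, THF, 0 °C → rt; then MeOH
Reagents that add atoms: none
Why: Borane reduction of both carboxylic acids leaves the tertiary carbinol stereocenter (the later oxirane carbon) untouched.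

Step 2
Reactants: 2 triol
Product: 3 2-[(4S)-2,2,4-trimethyl-1,3-dioxolan-4-yl]ethan-1-ol
Conditions: 2,2-dimethoxypropane, p-TsOH·H2O (cat.), acetone, rt
Reagents that add atoms: 2,2-dimethoxypropane, COC(C)(C)OC
Why: Acetonide formation under thermodynamic control favours the five-membered 1,2-dioxolane over the six-membered acetal and leaves the remote primary hydroxyl free.

Step 3
Reactants: 3 dioxolanyl ethanol
Product: 4 2-[(4S)-2,2,4-trimethyl-1,3-dioxolan-4-yl]acetaldehyde
Conditions: TEMPO (10 mol %), PhI(OAc)2, CH2Cl2, rt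
Reagents that add atoms: none
Why: Oxoammonium (TEMPO) oxidation of a primary alcohol stops at the aldehyde under neutral conditions that spare the acetonide.

Step 4
Reactants: 4 aldehyde; 5 methyl vinyl ketone
Product: 7 (4S)-4-[(4S)-2,2,4-trimethyl-1,3-dioxolan-4-yl]cyclohex-2-en-1-one, via keto aldehyde 6 (not isolated)
Conditions: (R)-2-[diphenyl(trimethylsilyloxy)methyl]pyrrolidine (10 mol %), ethyl 3,4-dihydroxybenzoate (20 mol %), 5 (1.5 equiv), neat, 4 °C; then Bn2NH·CF3CO2H (20 mol %), toluene, 50 °C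
Reagents that add atoms: none
Why: Enamine-catalysed Michael addition, in which the diarylsilyloxymethyl group shields one enamine face and so sets C7 (2R in 6), is followed by intramolecular aldol condensation of the methyl ketone onto the aldehyde (Robinson-type annulation).

Step 5
Reactants: 7 cyclohexenone
Product: 8 (2R,3R,4S)-2,3-dihydroxy-4-[(4S)-2,2,4-trimethyl-1,3-dioxolan-4-yl]cyclohexan-1-one
Conditions: OsO4 (2 mol %), NMO, acetone/H2O (4:1), 0 °C → rt
Reagents that add atoms: N-methylmorpholine N-oxide, C[N+]1([O-])CCOCC1; water, O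
Why: Upjohn cis-dihydroxylation of the enone double bond on the face opposite to the bulky neighbouring C7 substituent gives O-5 and O-6 cis to each other and trans to the side chain.

Step 6
Reactants: 8 keto diol
Product: 9 (2R,3R,4S)-2,3-bis(tert-butyldimethylsilyloxy)-4-[(4S)-2,2,4-trimethyl-1,3-dioxolan-4-yl]cyclohexan-1-one
Conditions: TBSOTf, 2,6-lutidine, CH2Cl2, −78 → 0 °C
Reagents that add atoms: tert-butyldimethylsilyl trifluoromethanesulfonate, CC(C)(C)[Si](C)(C)OS(=O)(=O)C(F)(F)F
Why: Silylation of both secondary hydroxyls gives a diol protection that is stable to Lewis acid and can later be removed in the presence of the side-chain acetonide.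

Step 7
Reactants: 9 bis-silyl ketone
Product: 10 (4S,5R,6R)-5,6-bis(tert-butyldimethylsilyloxy)-4-[(4S)-2,2,4-trimethyl-1,3-dioxolan-4-yl]cyclohex-2-en-1-one
Conditions: IBX (2.0 equiv), DMSO/fluorobenzene, 70 °C
Reagents that add atoms: none
Why: IBX dehydrogenation of the ketone acts on the only unhindered CH2–CH2 pair next to the carbonyl (C3a/C7a) and needs no strong base that could eliminate the β-silyloxy group.

Step 8
Reactants: 11 (±)-(E)-pent-3-en-2-ol
Product: 12 (2S,3S,4S)-3,4-epoxypentan-2-ol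
Conditions: Ti(OiPr)4 (10 mol %), L-(+)-diisopropyl tartrate (15 mol %), t-BuOOH (0.45 equiv), 4 Å MS, CH2Cl2, −20 °C
Reagents that add atoms: tert-butyl hydroperoxide, CC(C)(C)OO
Why: Sharpless kinetic resolution: the L-(+)-tartrate catalyst epoxidises the fast-reacting (S)-alcohol on the face that gives the erythro epoxy alcohol, and the slow (R)-alcohol is left behind and separated.

Step 9
Reactants: 12 epoxy alcohol
Product: 13 (3R,4S)-3,4-epoxypentan-2-one
Conditions: Dess–Martin periodinane, NaHCO3, CH2Cl2, 0 °C → rt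
Reagents that add atoms: none
Why: Buffered Dess–Martin oxidation removes the carbinol stereocenter and leaves the two epoxide stereocenters, which become C1 and C8, unchanged.

Step 10
Reactants: 13 epoxy ketone
Product: 14 tert-butyldimethyl({1-[(2R,3S)-3-methyloxiran-2-yl]ethenyl}oxy)silane
Conditions: KN(SiMe3)2, TBSCl (internal quench), THF, −78 °C
Reagents that add atoms: tert-butyldimethylsilyl chloride, CC(C)(C)[Si](C)(C)Cl
Why: Kinetic deprotonation occurs at the methyl group, not at the strained oxirane C–H, and O-silylation gives the 2-silyloxy alkene.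

Step 11
Reactants: 10 cyclohexenone; 14 silyl enol ether
Product: 15 trans-fused cyclobutane adduct: 3β,4β,7-tris(tert-butyldimethylsilyloxy)-7-[(2R,3S)-3-methyloxiran-2-yl]-5α-[(4S)-2,2,4-trimethyl-1,3-dioxolan-4-yl]bicyclo[4.2.0]octan-2-one (H-1 β, H-6 α; both C7 epimers)
Conditions: hν (350 nm, Pyrex), 14 (5 equiv), CH2Cl2, −60 °C
Reagents that add atoms: none
Why: Enone–alkene [2+2] photocycloaddition: the electron-rich 1,1-disubstituted alkene should add head-to-tail (its oxygen-bearing carbon to the enone β-carbon C7a), anti to the C7 substituent, and the twisted triplet enone should close mainly to the trans-fused ring; both epimers at the silyloxy carbon converge in step 13.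

Step 12
Reactants: 15 cyclobutane ketone
Product: 16 the 2-methylidene analogue of 15 (C4=CH2 in hydrindane numbering)
Conditions: Cp2TiMe2 (3 equiv), toluene, 70 °C, dark
Reagents that add atoms: dimethyltitanocene, [CH3-].[CH3-].[Ti+4].c1cc[cH-]c1.c1cc[cH-]c1
Why: Petasis methylenation is neither basic nor strongly Lewis acidic, so it installs the exocyclic methylene without epimerising the strained ring-fusion carbon C3a and without opening the epoxide, and it locks the trans fusion.

Step 13
Reactants: 16 epoxy cyclobutyl silyl ether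
Product: 17 (1S,3aR,5S,6R,7S,7aR)-5,6-bis(tert-butyldimethylsilyloxy)-1-[(1S)-1-hydroxyethyl]-4-methylidene-7-[(4S)-2,2,4-trimethyl-1,3-dioxolan-4-yl]octahydro-2H-inden-2-one
Conditions: BF3·OEt2 (1.2 equiv), CH2Cl2, −78 °C; sat. aq. NaHCO3
Reagents that add atoms: none
Why: BF3 coordinates the epoxide oxygen, and the strained cyclobutane bond C2–C7a, antiperiplanar to the C1–O bond, migrates from C2 to C1 while the resulting oxocarbenium ion loses its silyl group; this is the semipinacol rearrangement of a 2,3-epoxy silyl ether, run as a one-carbon enlargement of a cyclobutanol to a cyclopentanone. Ring B (C1–C2–C3–C3a–C7a) is therefore closed by a 1,2-shift: the four-membered ring grows by the epoxide carbon C1. C7a migrates with retention, so the trans ring fusion of the photoadduct is carried into the hydrindanone; C1 is formed with inversion at the epoxide carbon and C8 keeps its oxygen and configuration, so both are dictated by the (2R,3S)-epoxide. The step needs C7a to migrate in preference to C3, which the higher migratory aptitude of the secondary, more electron-rich carbon and the relief of strain of the trans-fused four-membered ring should secure. It also needs the dioxolane, the secondary silyl ethers and the exocyclic alkene to survive, which the low temperature and the assistance of the migrating bond make plausible.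

Step 14
Reactants: 17 β-hydroxy ketone
Product: 18 (1S)-1-[(1S,3aR,5S,6R,7S,7aR)-5,6-bis(tert-butyldimethylsilyloxy)-4-methylidene-2-oxo-7-[(4S)-2,2,4-trimethyl-1,3-dioxolan-4-yl]octahydro-1H-inden-1-yl]ethyl acetate
Conditions: Ac2O, pyridine, DMAP (5 mol %), CH2Cl2, 0 °C
Reagents that add atoms: acetic anhydride, CC(=O)OC(C)=O
Why: Mild acetylation of the only free hydroxyl at 0 °C avoids retro-aldol cleavage and elimination of the β-oxygenated ketone.

Step 15
Reactants: 18 bis-silyl ether
Product: 19 (1S)-1-[(1S,3aR,5S,6R,7S,7aR)-5,6-dihydroxy-4-methylidene-2-oxo-7-[(4S)-2,2,4-trimethyl-1,3-dioxolan-4-yl]octahydro-1H-inden-1-yl]ethyl acetate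
Conditions: HF·pyridine, pyridine/THF, 0 °C → rt
Reagents that add atoms: none
Why: Buffered fluoride desilylation is weakly acidic, so the β-acetoxy ketone does not eliminate and the acetonide stays.

Step 16
Reactants: 19 diol; 20 (R)-2-methylbutanoic acid
Product: 22 (1S,3aR,5S,6R,7S,7aR)-1-[(1S)-1-acetoxyethyl]-5-hydroxy-4-methylidene-2-oxo-7-[(4S)-2,2,4-trimethyl-1,3-dioxolan-4-yl]octahydro-1H-inden-6-yl (2R)-2-methylbutanoate, via acid chloride 21 (not isolated)
Conditions: 20, (COCl)2, DMF (cat.), CH2Cl2, 0 °C → rt, evaporate; then 19, Me2SnCl2 (10 mol %), K2CO3, THF, rt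
Reagents that add atoms: none
Why: Tin-catalysed regioselective acylation: the cis-diol forms a stannylene-type chelate in which the equatorial oxygen (O-6) is the nucleophilic one, and the base-free formation of the acid chloride and the heterogeneous base keep the α-stereocenter of the acyl group intact.

Step 17
Reactants: 23 (S)-but-3-yn-2-ol
Product: 25 (2S,3E)-4-iodo-3-methylbut-3-en-2-ol, via alkenylalane 24 (not isolated)
Conditions: Me3Al (3 equiv), Cp2ZrCl2 (25 mol %), CH2Cl2, 0 °C → rt; then I2, THF, −30 → 0 °C; aq. K2CO3 work-up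
Reagents that add atoms: trimethylaluminium, C[Al](C)C; iodine, II
Why: Negishi carboalumination adds methyl and aluminium syn across the alkyne, and iodinolysis with retention gives the (E)-vinyl iodide.

Step 18
Reactants: 25 vinyl iodide
Product: 26 (2E,4S)-4-hydroxy-3-methylpent-2-enoic acid
Conditions: Pd(OAc)2 (5 mol %), PPh3 (10 mol %), CO (1 atm), Et3N, DMF/H2O (4:1), 50 °C; then acidify
Reagents that add atoms: carbon monoxide, [C-]#[O+]; water, O
Why: Palladium-catalysed hydroxycarbonylation of a vinyl iodide proceeds with retention of alkene geometry, and the (E)-acid cannot lactonise onto the hydroxyl.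

Step 19
Reactants: 26 hydroxy acid
Product: 27 (2E,4S)-4-acetoxy-3-methylpent-2-enoic acid
Conditions: Ac2O, pyridine, DMAP (cat.), CH2Cl2, 0 °C → rt; aqueous work-up
Reagents that add atoms: acetic anhydride, CC(=O)OC(C)=O
Why: O-Acetylation of the secondary alcohol; the mixed anhydride formed at the carboxyl group is hydrolysed on work-up.

Step 20
Reactants: 22 C5 alcohol; 27 acetoxy acid
Product: 28 (1S,3aR,5S,6R,7S,7aR)-1-[(1S)-1-acetoxyethyl]-4-methylidene-6-{[(2R)-2-methylbutanoyl]oxy}-2-oxo-7-[(4S)-2,2,4-trimethyl-1,3-dioxolan-4-yl]octahydro-1H-inden-5-yl (2E,4S)-4-acetoxy-3-methylpent-2-enoate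
Conditions: DCC, DMAP (10 mol %), CH2Cl2, 0 °C → rt
Reagents that add atoms: none
Why: Steglich esterification of the remaining axial, allylic hydroxyl, with only catalytic DMAP so that the β-acetoxy ketone does not eliminate and the neighbouring ester does not migrate.

Step 21
Reactants: 28 acetonide
Product: 29 the corresponding 7-[(2S)-1,2-dihydroxypropan-2-yl] compound
Conditions: AcOH/H2O (4:1), 40 °C
Reagents that add atoms: none
Why: Mild acid hydrolysis of the terminal acetonide should leave the three esters, the β-acetoxy ketone and the allylic ester intact.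

Step 22
Reactants: 29 primary/tertiary 1,2-diol
Product: 30 target, (1S,3aR,5S,6R,7S,7aR)-1-[(1S)-1-acetoxyethyl]-4-methylidene-6-{[(2R)-2-methylbutanoyl]oxy}-7-[(2S)-2-methyloxiran-2-yl]-2-oxooctahydro-1H-inden-5-yl (2E,4S)-4-acetoxy-3-methylpent-2-enoate
Conditions: PPh3, DIAD, toluene, 0 → 60 °C
Reagents that add atoms: none
Why: Mitsunobu cyclodehydration activates the primary hydroxyl and the tertiary oxygen displaces it, so the oxirane closes under neutral conditions with retention at the tertiary carbon.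

## Compound list

1 | (S)-citramalic acid, (2S)-2-hydroxy-2-methylbutanedioic acid | OC(=O)C[C@@](O)(C)C(=O)O | starting material
2 | (2S)-2-methylbutane-1,2,4-triol | OCC[C@@](O)(C)CO | intermediate
3 | 2-[(4S)-2,2,4-trimethyl-1,3-dioxolan-4-yl]ethan-1-ol | OCC[C@@]1(C)COC(C)(C)O1 | intermediate
4 | 2-[(4S)-2,2,4-trimethyl-1,3-dioxolan-4-yl]acetaldehyde | O=CC[C@@]1(C)COC(C)(C)O1 | intermediate
5 | methyl vinyl ketone | C=CC(C)=O | starting material
6 | (2R)-5-oxo-2-[(4S)-2,2,4-trimethyl-1,3-dioxolan-4-yl]hexanal | CC(=O)CC[C@H]([C@@]1(C)COC(C)(C)O1)C=O | intermediate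
7 | (4S)-4-[(4S)-2,2,4-trimethyl-1,3-dioxolan-4-yl]cyclohex-2-en-1-one | O=C1CC[C@H]([C@@]2(C)COC(C)(C)O2)C=C1 | intermediate
8 | (2R,3R,4S)-2,3-dihydroxy-4-[(4S)-2,2,4-trimethyl-1,3-dioxolan-4-yl]cyclohexan-1-one | O=C1CC[C@H]([C@@]2(C)COC(C)(C)O2)[C@@H](O)[C@H]1O | intermediate
9 | (2R,3R,4S)-2,3-bis(tert-butyldimethylsilyloxy)-4-[(4S)-2,2,4-trimethyl-1,3-dioxolan-4-yl]cyclohexan-1-one | O=C1CC[C@H]([C@@]2(C)COC(C)(C)O2)[C@@H](O[Si](C)(C)C(C)(C)C)[C@H]1O[Si](C)(C)C(C)(C)C | intermediate
10 | (4S,5R,6R)-5,6-bis(tert-butyldimethylsilyloxy)-4-[(4S)-2,2,4-trimethyl-1,3-dioxolan-4-yl]cyclohex-2-en-1-one | O=C1C=C[C@H]([C@@]2(C)COC(C)(C)O2)[C@@H](O[Si](C)(C)C(C)(C)C)[C@H]1O[Si](C)(C)C(C)(C)C | intermediate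
11 | (±)-(E)-pent-3-en-2-ol | C/C=C/C(C)O | starting material
12 | (2S,3S,4S)-3,4-epoxypentan-2-ol | C[C@H](O)[C@@H]1O[C@H]1C | intermediate
13 | (3R,4S)-3,4-epoxypentan-2-one | CC(=O)[C@@H]1O[C@H]1C | intermediate
14 | tert-butyldimethyl({1-[(2R,3S)-3-methyloxiran-2-yl]ethenyl}oxy)silane | C=C(O[Si](C)(C)C(C)(C)C)[C@@H]1O[C@H]1C | intermediate
15 | trans-fused 3β,4β,7-tris(tert-butyldimethylsilyloxy)-7-[(2R,3S)-3-methyloxiran-2-yl]-5α-[(4S)-2,2,4-trimethyl-1,3-dioxolan-4-yl]bicyclo[4.2.0]octan-2-one (H-1 β, H-6 α, C7 epimers) | O=C1[C@@H]2CC(O[Si](C)(C)C(C)(C)C)([C@@H]3O[C@H]3C)[C@H]2[C@H]([C@@]2(C)COC(C)(C)O2)[C@@H](O[Si](C)(C)C(C)(C)C)[C@H]1O[Si](C)(C)C(C)(C)C | intermediate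
16 | 2-methylidene analogue of 15 | C=C1[C@@H]2CC(O[Si](C)(C)C(C)(C)C)([C@@H]3O[C@H]3C)[C@H]2[C@H]([C@@]2(C)COC(C)(C)O2)[C@@H](O[Si](C)(C)C(C)(C)C)[C@H]1O[Si](C)(C)C(C)(C)C | intermediate
17 | (1S,3aR,5S,6R,7S,7aR)-5,6-bis(tert-butyldimethylsilyloxy)-1-[(1S)-1-hydroxyethyl]-4-methylidene-7-[(4S)-2,2,4-trimethyl-1,3-dioxolan-4-yl]octahydro-2H-inden-2-one | C=C1[C@@H]2CC(=O)[C@H]([C@H](C)O)[C@H]2[C@H]([C@@]2(C)COC(C)(C)O2)[C@@H](O[Si](C)(C)C(C)(C)C)[C@H]1O[Si](C)(C)C(C)(C)C | intermediate
18 | C8 acetate of 17 | C=C1[C@@H]2CC(=O)[C@H]([C@H](C)OC(C)=O)[C@H]2[C@H]([C@@]2(C)COC(C)(C)O2)[C@@H](O[Si](C)(C)C(C)(C)C)[C@H]1O[Si](C)(C)C(C)(C)C | intermediate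
19 | 5β,6β-diol from 18 | C=C1[C@@H]2CC(=O)[C@H]([C@H](C)OC(C)=O)[C@H]2[C@H]([C@@]2(C)COC(C)(C)O2)[C@@H](O)[C@H]1O | intermediate
20 | (R)-2-methylbutanoic acid | CC[C@@H](C)C(=O)O | starting material
21 | (2R)-2-methylbutanoyl chloride | CC[C@@H](C)C(=O)Cl | intermediate
22 | C6 (2R)-2-methylbutanoate of 19 (C5 hydroxyl free) | C=C1[C@@H]2CC(=O)[C@H]([C@H](C)OC(C)=O)[C@H]2[C@H]([C@@]2(C)COC(C)(C)O2)[C@@H](OC(=O)[C@H](C)CC)[C@H]1O | intermediate
23 | (S)-but-3-yn-2-ol | C#C[C@H](C)O | starting material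
24 | dimethyl[(1E,3S)-3-(dimethylalumanyloxy)-2-methylbut-1-enyl]alumane | C[Al](C)/C=C(\C)[C@H](C)O[Al](C)C | intermediate
25 | (2S,3E)-4-iodo-3-methylbut-3-en-2-ol | I/C=C(\C)[C@H](C)O | intermediate
26 | (2E,4S)-4-hydroxy-3-methylpent-2-enoic acid | OC(=O)/C=C(\C)[C@H](C)O | intermediate
27 | (2E,4S)-4-acetoxy-3-methylpent-2-enoic acid | OC(=O)/C=C(\C)[C@H](C)OC(C)=O | intermediate
28 | C5 (2E,4S)-4-acetoxy-3-methylpent-2-enoate of 22 (side-chain acetonide) | C=C1[C@@H]2CC(=O)[C@H]([C@H](C)OC(C)=O)[C@H]2[C@H]([C@@]2(C)COC(C)(C)O2)[C@@H](OC(=O)[C@H](C)CC)[C@H]1OC(=O)/C=C(\C)[C@H](C)OC(C)=O | intermediate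
29 | 7-[(2S)-1,2-dihydroxypropan-2-yl] triester from 28 | C=C1[C@@H]2CC(=O)[C@H]([C@H](C)OC(C)=O)[C@H]2[C@H]([C@@](O)(C)CO)[C@@H](OC(=O)[C@H](C)CC)[C@H]1OC(=O)/C=C(\C)[C@H](C)OC(C)=O | intermediate
30 | (1S,3aR,5S,6R,7S,7aR)-1-[(1S)-1-acetoxyethyl]-4-methylidene-6-{[(2R)-2-methylbutanoyl]oxy}-7-[(2S)-2-methyloxiran-2-yl]-2-oxooctahydro-1H-inden-5-yl (2E,4S)-4-acetoxy-3-methylpent-2-enoate | C=C1[C@@H]2CC(=O)[C@H]([C@H](C)OC(C)=O)[C@H]2[C@H]([C@@]2(C)CO2)[C@@H](OC(=O)[C@H](C)CC)[C@H]1OC(=O)/C=C(\C)[C@H](C)OC(C)=O | target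

## Step count and risks

Total step count: 22 steps. Longest linear sequence: 16 steps (steps 1–7, 11–16, 20–22).

**Step 11.** What may go wrong: loss of control over orientation (head-to-head addition), face and ring-fusion geometry in the cycloaddition, made worse by the bulk of the alkene 14, which is costly to use in excess. Fallback: starting from 10, irradiation with the small and cheap 1,1-diethoxyethene should give the trans-fused ketal adduct F1. Methylenation with Cp2TiMe2 gives the methylidene ketal F2, and mild hydrolysis (oxalic acid on wet SiO2) gives the cyclobutanone F3. Addition of (E)-prop-1-enyllithium and trapping of the alkoxide with TBSOTf gives the allylic silyl ether F4. Shi epoxidation with the enantiomer of the fructose-derived ketone and Oxone then gives 16, where the route is rejoined.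

**Step 13.** What may go wrong: migration of C3 in place of C7a, or opening of the epoxide without migration. Fallback: starting from 10 and going through the cyclobutanone F3 (made as in the fallback for step 11), propynylmagnesium bromide gives the 1-alkynylcyclobutanol F5. Ring enlargement with Ph3PAuCl/AgSbF6 (alkyne activation, then migration of the more substituted C7a onto C1) gives the (E)-2-ethylidene cyclopentanone F6. Copper-catalysed conjugate borylation (CuCl, NaOtBu, a chiral bisphosphine chosen for the (S)-configured C8, B2pin2, MeOH) gives the boronate F7, and oxidation with NaBO3·4H2O returns to the route at 17.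

**Step 16.** What may go wrong: acylation at O-5 in place of O-6, or acyl migration between the two cis oxygens. Fallback: starting from 19, the more accessible allylic O-5 is silylated with the bulky TBDPSCl/imidazole to give the mono-silyl ether F8. The remaining O-6 is acylated with 20 (DCC, DMAP) to give the ester F9, and HF·pyridine removes the TBDPS group to come back at 22.

## Further compounds

F1 | step 11 | trans-fused 3β,4β-bis(tert-butyldimethylsilyloxy)-7,7-diethoxy-5α-[(4S)-2,2,4-trimethyl-1,3-dioxolan-4-yl]bicyclo[4.2.0]octan-2-one | O=C1[C@@H]2CC(OCC)(OCC)[C@H]2[C@H]([C@@]2(C)COC(C)(C)O2)[C@@H](O[Si](C)(C)C(C)(C)C)[C@H]1O[Si](C)(C)C(C)(C)C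
F2 | step 11 | 2-methylidene analogue of F1 | C=C1[C@@H]2CC(OCC)(OCC)[C@H]2[C@H]([C@@]2(C)COC(C)(C)O2)[C@@H](O[Si](C)(C)C(C)(C)C)[C@H]1O[Si](C)(C)C(C)(C)C
F3 | step 11 | trans-fused cyclobutanone from F2 | C=C1[C@@H]2CC(=O)[C@H]2[C@H]([C@@]2(C)COC(C)(C)O2)[C@@H](O[Si](C)(C)C(C)(C)C)[C@H]1O[Si](C)(C)C(C)(C)C
F4 | step 11 | tert-butyldimethylsilyl ether of the 1-[(E)-prop-1-enyl]cyclobutanol from F3 | C=C1[C@@H]2CC(O[Si](C)(C)C(C)(C)C)(/C=C/C)[C@H]2[C@H]([C@@]2(C)COC(C)(C)O2)[C@@H](O[Si](C)(C)C(C)(C)C)[C@H]1O[Si](C)(C)C(C)(C)C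
F5 | step 13 | 1-(prop-1-ynyl)cyclobutanol from F3 | C=C1[C@@H]2CC(O)(C#CC)[C@H]2[C@H]([C@@]2(C)COC(C)(C)O2)[C@@H](O[Si](C)(C)C(C)(C)C)[C@H]1O[Si](C)(C)C(C)(C)C
F6 | step 13 | (E)-1-ethylidene trans-hydrindan-2-one | C=C1[C@@H]2CC(=O)/C(=C/C)[C@H]2[C@H]([C@@]2(C)COC(C)(C)O2)[C@@H](O[Si](C)(C)C(C)(C)C)[C@H]1O[Si](C)(C)C(C)(C)C
F7 | step 13 | C8 pinacol boronate of the hydrindanone | C=C1[C@@H]2CC(=O)[C@H]([C@H](C)B3OC(C)(C)C(C)(C)O3)[C@H]2[C@H]([C@@]2(C)COC(C)(C)O2)[C@@H](O[Si](C)(C)C(C)(C)C)[C@H]1O[Si](C)(C)C(C)(C)C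
F8 | step 16 | 5-O-tert-butyldiphenylsilyl ether of 19 | C=C1[C@@H]2CC(=O)[C@H]([C@H](C)OC(C)=O)[C@H]2[C@H]([C@@]2(C)COC(C)(C)O2)[C@@H](O)[C@H]1O[Si](c1ccccc1)(c1ccccc1)C(C)(C)C
F9 | step 16 | 6-O-[(2R)-2-methylbutanoyl] derivative of F8 | C=C1[C@@H]2CC(=O)[C@H]([C@H](C)OC(C)=O)[C@H]2[C@H]([C@@]2(C)COC(C)(C)O2)[C@@H](OC(=O)[C@H](C)CC)[C@H]1O[Si](c1ccccc1)(c1ccccc1)C(C)(C)C
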